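Ring B is not brought in as a ready-made arene but assembled last. Cutting the C1'–C6' and C2'–C3' bonds unravels it to a terminal alkyne on C2 of the tetramethoxychromone and 3,4-dimethoxyfuran. One operation, a (4+2) cycloaddition followed by acid-induced opening of the oxygen bridge, builds the whole ring and exploits its substitution pattern: the furan oxygen becomes the single free hydroxyl at C3', the furan methoxy groups become those at C4' and C5', and C2' and C6' stay as CH, so no phenol ever needs protection. The precursor, 2-ethynyl-5,6,7,8-tetramethoxychromone, is reached in four steps from 1,2,3,4-tetramethoxybenzene.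

Key step: step 5

Remark: 3,4-dimethoxyfuran is taken as a purchasable reagent; the oxanorbornadiene intermediate is racemic and its bridgehead centres vanish on aromatisation, so the achiral target needs no stereocontrol.

Step 1
Reactants: 1 1,2,3,4-tetramethoxybenzene
Product: 4 2,3,4,5-tetramethoxyphenol, via 2,3,4,5-tetramethoxyphenyllithium 2 (not isolated), via lithium aryltrimethoxyborate 3 (not isolated)
Conditions: n-C4H9Li, N,N,N',N'-tetramethylethylenediamine, THF, 0 °C; B(OCH3)3, −78 °C to rt; CH3CO2H, 30% aq. H2O2, 0 °C to rt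
Reagents that add atoms: hydrogen peroxide, OO
Why: Directed ortho-lithiation next to a methoxy group (the two free ring positions are equivalent), trapping as the borate and peroxide-induced 1,2-migration of the aryl group from boron to oxygen make up a known one-pot arene hydroxylation, and the acidic medium should spare the electron-rich phenol from over-oxidation.

Step 2
Reactants: 4 2,3,4,5-tetramethoxyphenol
Product: 6 1-(2-hydroxy-3,4,5,6-tetramethoxyphenyl)ethanone, via 2,3,4,5-tetramethoxyphenyl acetate 5 (not isolated)
Conditions: CH3CO2H, BF3·O(C2H5)2 (3 equiv), 80 °C; then H2O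
Reagents that add atoms: acetic acid, CC(=O)O
Why: Lewis-acid-promoted O-acetylation and Fries rearrangement (net Friedel–Crafts acylation) can only reach the one free ring carbon, which lies ortho to the hydroxyl and is activated by three oxygen substituents, and the hydrogen-bonded ortho-hydroxy ketone should resist further reaction.

Step 3
Reactants: 6 1-(2-hydroxy-3,4,5,6-tetramethoxyphenyl)ethanone; 7 ethyl diethoxyacetate
Product: 10 5,6,7,8-tetramethoxy-4-oxo-4H-chromene-2-carbaldehyde, via diethoxy diketone 8 (not isolated), via 2-(diethoxymethyl)chromone 9 (not isolated)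
Conditions: NaH (3 equiv), THF, 0 °C to reflux; then CH3CO2H, 3 M aq. HCl, 80 °C
Reagents that add atoms: water, O
Why: Crossed Claisen condensation of the ketone dianion with the activated α,α-dialkoxy ester should give the β-diketone, and hot aqueous acid then brings about the usual chromone cyclodehydration (phenol oxygen onto the distal ketone) together with hydrolysis of the acetal to the aldehyde.

Step 4
Reactants: 10 5,6,7,8-tetramethoxy-4-oxo-4H-chromene-2-carbaldehyde
Product: 11 2-ethynyl-5,6,7,8-tetramethoxy-4H-chromen-4-one
Conditions: CH3C(O)C(N2)P(O)(OCH3)2, K2CO3, CH3OH, 0 °C to rt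
Reagents that add atoms: dimethyl (1-diazo-2-oxopropyl)phosphonate, COP(=O)(OC)C(=[N+]=[N-])C(C)=O
Why: In this Ohira–Bestmann (Seyferth–Gilbert) homologation, methanolysis frees the diazomethylphosphonate anion, which olefinates the aldehyde, by far the most electrophilic carbonyl present, and loss of N2 with a 1,2-hydrogen shift of the alkylidene carbene should give the terminal alkyne.

Step 5
Reactants: 11 2-ethynyl-5,6,7,8-tetramethoxy-4H-chromen-4-one; 12 3,4-dimethoxyfuran
Product: 14 3'-hydroxy-5,6,7,8,4',5'-hexamethoxyflavone, via oxanorbornadiene adduct 13 (not isolated)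
Conditions: 12 (3 equiv), toluene, 100 °C, sealed tube; evaporate excess 12; 4-CH3C6H4SO3H (anhydrous, 20 mol%), toluene, 0 °C to rt
Reagents that add atoms: none
Why: The electron-rich furan adds through its C2 and C5 across the ethynyl group, whose terminal carbon is the δ-acceptor position of the vinylogous ynone formed with the chromone C2=C3–C4=O unit, in a concerted normal-demand (4+2) cycloaddition to give the 5,6-dimethoxy-7-oxanorbornadiene 13; protonation of the bridge oxygen, heterolysis of one C–O bond and loss of the proton from the carbinol carbon of the arenium ion then give the phenol. The closest known chemistry is the Diels–Alder addition of furans to acetylenic ketones and esters followed by acid isomerisation of the 7-oxanorbornadiene to a phenol. Ring B closes by intermolecular (4+2) annulation, the C1'–C6' and C2'–C3' bonds forming in one suprafacial event, so no exo/endo ring-closure classification applies. The two bridgehead centres of 13 arise as a racemate and are erased on aromatisation, so nothing has to control them. The cycloaddition has no regiochemical issue because C2 and C5 of the furan are equivalent, and the alkyne should react in preference to the trisubstituted C2=C3 bond, which is tied into the pyranone π-system. The selectivity that matters is which C–O bond breaks: cleavage at C6'–O spreads the charge over C6', C2' and the methoxy-bearing C4' with the chromonyl group on the nodal C1', whereas cleavage at C3'–O would put charge on C1' beside the electron-poor chromone C2, so the hydroxyl should stay on C3', and a 1,2-hydride shift in the cation leads to the same phenol.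

Compound list
1 | 1,2,3,4-tetramethoxybenzene | COc1ccc(OC)c(OC)c1OC | starting material
2 | 2,3,4,5-tetramethoxyphenyllithium | [Li]c1cc(OC)c(OC)c(OC)c1OC | intermediate
3 | lithium trimethoxy(2,3,4,5-tetramethoxyphenyl)borate | [Li+].CO[B-](OC)(OC)c1cc(OC)c(OC)c(OC)c1OC | intermediate
4 | 2,3,4,5-tetramethoxyphenol | Oc1cc(OC)c(OC)c(OC)c1OC | intermediate
5 | 2,3,4,5-tetramethoxyphenyl acetate | CC(=O)Oc1cc(OC)c(OC)c(OC)c1OC | intermediate
6 | 1-(2-hydroxy-3,4,5,6-tetramethoxyphenyl)ethanone | CC(=O)c1c(O)c(OC)c(OC)c(OC)c1OC | intermediate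
7 | ethyl diethoxyacetate | CCOC(OCC)C(=O)OCC | starting material
8 | 4,4-diethoxy-1-(2-hydroxy-3,4,5,6-tetramethoxyphenyl)butane-1,3-dione | CCOC(OCC)C(=O)CC(=O)c1c(O)c(OC)c(OC)c(OC)c1OC | intermediate
9 | 2-(diethoxymethyl)-5,6,7,8-tetramethoxy-4H-chromen-4-one | CCOC(OCC)c1cc(=O)c2c(OC)c(OC)c(OC)c(OC)c2o1 | intermediate
10 | 5,6,7,8-tetramethoxy-4-oxo-4H-chromene-2-carbaldehyde | O=Cc1cc(=O)c2c(OC)c(OC)c(OC)c(OC)c2o1 | intermediate
11 | 2-ethynyl-5,6,7,8-tetramethoxy-4H-chromen-4-one | C#Cc1cc(=O)c2c(OC)c(OC)c(OC)c(OC)c2o1 | intermediate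
12 | 3,4-dimethoxyfuran | COc1cocc1OC | starting material
13 | 2-(5,6-dimethoxy-7-oxabicyclo[2.2.1]hepta-2,5-dien-2-yl)-5,6,7,8-tetramethoxy-4H-chromen-4-one (racemic, one enantiomer drawn; the bridge fixes the relative configuration of the two bridgeheads) | COC1=C(OC)[C@@H]2O[C@H]1C=C2c1cc(=O)c2c(OC)c(OC)c(OC)c(OC)c2o1 | intermediate
14 | 3'-hydroxy-5,6,7,8,4',5'-hexamethoxyflavone | COc1cc(-c2cc(=O)c3c(OC)c(OC)c(OC)c(OC)c3o2)cc(O)c1OC | target

Total step count: 5. Longest linear sequence: 5 steps (1 → 4 → 6 → 10 → 11 → 14).

Steps most likely to fail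

Step 5. Several things may go wrong.
- The cycloaddition may be too slow for an alkyne that is activated only through vinylogy, so that thermal decay of the furan or a second furan addition to the strained adduct overtakes it.
- The bridge may open at the C3'–O bond and move the hydroxyl to C6'.
- Wet acid may hydrolyse the bis-enol ether before it aromatises.

The fallback builds ring B in the classical way. It sets out from 6 and returns at 14.
- Claisen–Schmidt condensation of 6 with commercial 3-(benzyloxy)-4,5-dimethoxybenzaldehyde (KOH, C2H5OH, rt) should give the chalcone (E)-3-[3-(benzyloxy)-4,5-dimethoxyphenyl]-1-(2-hydroxy-3,4,5,6-tetramethoxyphenyl)prop-2-en-1-one F1.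
- Oxidative cyclisation with I2 (cat.) in DMSO at 120 °C should give 3'-(benzyloxy)-5,6,7,8,4',5'-hexamethoxyflavone F2.
- Hydrogenolysis (H2, zerovalent palladium on carbon, ethyl acetate, rt) frees the 3'-hydroxyl and gives 14.

Step 4. The diazomethylphosphonate anion may add as a 1,3-dipole across the C2=C3 bond, which is flanked by two carbonyl groups, instead of olefinating the aldehyde. Methoxide may also open the pyranone at C2 or add to the newly formed conjugated alkyne.

The fallback installs the alkyne before the pyranone is closed. It sets out from 6 and returns at 11.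
- Esterification of 6 with commercial 3-(trimethylsilyl)propiolic acid (dicyclohexylcarbodiimide, 4-(dimethylamino)pyridine, CH2Cl2) should give 2-acetyl-3,4,5,6-tetramethoxyphenyl 3-(trimethylsilyl)prop-2-ynoate F3.
- Baker–Venkataraman acyl transfer (LiN(SiMe3)2, THF, −78 to 0 °C) should give 1-(2-hydroxy-3,4,5,6-tetramethoxyphenyl)-5-(trimethylsilyl)pent-4-yne-1,3-dione F4.
- Cyclodehydration (CH3CO2H, cat. H2SO4, rt) should give 5,6,7,8-tetramethoxy-2-[(trimethylsilyl)ethynyl]-4H-chromen-4-one F5.
- Buffered desilylation ((n-C4H9)4NF, CH3CO2H, THF, 0 °C) gives 11.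

Step 3. C-acylation of the dianion may stay incomplete, and the acetal, which sits on an electron-poor carbon, may hydrolyse slowly. The aldehyde may also be lost as its hydrate or degrade in hot acid.

The fallback reaches the aldehyde through the ester oxidation level. It sets out from 6 and returns at 10.
- Claisen condensation of 6 with diethyl oxalate (NaOC2H5, C2H5OH, reflux; then HCl) and cyclisation should give ethyl 5,6,7,8-tetramethoxy-4-oxo-4H-chromene-2-carboxylate F6.
- Chemoselective reduction of the activated ester (NaBH4, CH3OH, 0 °C) should give 2-(hydroxymethyl)-5,6,7,8-tetramethoxy-4H-chromen-4-one F7.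
- Oxidation of the allylic-type alcohol (MnO2, CH2Cl2, rt) gives 10.

Further compounds
F1 | step 5 | (E)-3-[3-(benzyloxy)-4,5-dimethoxyphenyl]-1-(2-hydroxy-3,4,5,6-tetramethoxyphenyl)prop-2-en-1-one | COc1cc(/C=C/C(=O)c2c(O)c(OC)c(OC)c(OC)c2OC)cc(OCc2ccccc2)c1OC
F2 | step 5 | 3'-(benzyloxy)-5,6,7,8,4',5'-hexamethoxyflavone | COc1cc(-c2cc(=O)c3c(OC)c(OC)c(OC)c(OC)c3o2)cc(OCc2ccccc2)c1OC
F3 | step 4 | 2-acetyl-3,4,5,6-tetramethoxyphenyl 3-(trimethylsilyl)prop-2-ynoate | CC(=O)c1c(OC(=O)C#C[Si](C)(C)C)c(OC)c(OC)c(OC)c1OC
F4 | step 4 | 1-(2-hydroxy-3,4,5,6-tetramethoxyphenyl)-5-(trimethylsilyl)pent-4-yne-1,3-dione | C[Si](C)(C)C#CC(=O)CC(=O)c1c(O)c(OC)c(OC)c(OC)c1OC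
F5 | step 4 | 5,6,7,8-tetramethoxy-2-[(trimethylsilyl)ethynyl]-4H-chromen-4-one | C[Si](C)(C)C#Cc1cc(=O)c2c(OC)c(OC)c(OC)c(OC)c2o1
F6 | step 3 | ethyl 5,6,7,8-tetramethoxy-4-oxo-4H-chromene-2-carboxylate | CCOC(=O)c1cc(=O)c2c(OC)c(OC)c(OC)c(OC)c2o1
F7 | step 3 | 2-(hydroxymethyl)-5,6,7,8-tetramethoxy-4H-chromen-4-one | OCc1cc(=O)c2c(OC)c(OC)c(OC)c(OC)c2o1
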